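## Structural features

The target is an elemane-type sesquiterpenoid built on a single cyclohexane (ring A, C5–C10 in elemane numbering) that carries a substituent on every ring carbon except C9. C10 is quaternary (methyl C14 and vinyl C1=C2), C5 bears the 3-hydroxyprop-1-en-2-yl group (C4(=C3)–C15–OH), C6 a free hydroxyl, C7 the acrylic acid C11(=C13)–C12O2H and C8 an ester oxygen, so five stereocentres (C10, C5, C6, C7, C8) are contiguous. The C10 vinyl group, the C5 branch, O6 and C11 lie on one face of the ring, the C10 methyl and O8 on the other; in the chair the vinyl group and O6 are axial and the rest equatorial. O8 is acylated by (2Z)-4-acetoxy-2-methylbut-2-enoic acid, whose carbonyl and acetoxymethyl groups are cis. Fragile points are the γ-hydroxy acid (C12 and O6 are cis and close to an α-methylene lactone under acid or on carboxyl activation), the Z-enoate (it can isomerise or collapse to a butenolide), the base-labile primary allylic acetate, and C5, which is epimerisable whenever C6 is a carbonyl. The real difficulty is the all-cis C5/C6/C7 array next to the quaternary centre, together with the need to tell three hydroxyls and two carboxyl groups apart at the end. The key step exploits the fact that O6, C11 and O8 sit on three adjacent ring carbons with C11 cis to O6 and trans to O8: a two-carbon unit tethered to O6 can only reach the same face of C7 across a C7=C8 double bond, and the C8 radical left behind can be oxygenated from the opposite face.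

## Logic of the disconnections

39 from 38: the two O–Si bonds (O6, O15) and the silylethyl ester bond at C12 are cut last. The free γ-hydroxy acid can lactonise, so it is released only in the final step and under non-acidic fluoride conditions. The demand is that the C12 ester falls no later than the O6 silyl ether and that the acetate and Z-enoate survive.

38 from 31 and 36: the O8–acyl bond is cut. The most labile unit arrives as late as possible, and with O6, O15 and C12 blocked, O8 is the only nucleophile. The forward acylation must reach a hindered secondary alcohol without Z to E isomerisation of 36.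

36 from 35 and 32: the Z geometry of 36 is traced to the ring of 32. The cut is the lactone C–O bond (opened) plus the acetate and benzylic ester bonds. The opened hydroxy carboxylate 33 must be trapped on both oxygens before it recloses.

31 from 30: the N–O bond is cut. O8 was delivered in the key step as an aminoxy ether, which serves as its protecting group and keeps O8 distinct from O6. The reduction must spare the acrylate and the silicon groups.

30 from 29 and 26: the C12 ester bond and the O6–Si bond are cut and O6–C12 is reconnected as the cis-fused lactone. The lactone is opened while O8 is still masked, so that O6 can be silylated alone. The forward step must silylate a hindered axial hydroxyl faster than the hydroxy acid recloses.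

26 from 23, and 23 from 22 and 21: C11=C13 is cut to a one-carbon iminium electrophile, and the C12 carbonyl is traced to the acetal carbon. The acetal hydrolysis dictates an acid-stable silyl group on O15, and the oxidation must leave the N–O bond and four alkenes alone.

21 from 19 and 20 (key disconnection): C7–C11 and C8–O8 are cut. One step then supplies a ring, the C11–C12 unit, O8 and the C7 and C8 stereocentres from a cyclohexenol. The demand is that 5-exo closure outruns capture of the first radical by 20 and that 20 attacks C8 anti to the new ring.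

19 from 17 and 18, and 17 from 16 and 15: the O6–C12 acetal bond and the C–Br bond go back to the enol ether 18. The C6–H bond is cut to a ketone because the carbinol configuration in 15 is not controlled and is better erased and reset. Hydride must come from the face opposite the C5 branch and the C10 vinyl group, and C5 must not epimerise in 16.

15 from 14, 14 from 13, and 13 from 12 and 11: the C7=C8 bond is cut by metathesis and C6–C7 by vinyl addition, with a redox adjustment at C6. The ring closure must choose the allyl and vinyl carbinol pair over the hindered C10 vinyl group and the 1,1-disubstituted C3=C4.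

11 from 8: the C5–C10 bond is cut by a [3,3] shift. This creates the quaternary centre and C5 in one step from an achiral ester. It demands control of enolate geometry and of the enantiotopic face by a chiral boron reagent.

8 from 7, 5, 4 and 3, and 3 from 1: the ester C–O bond is cut to an anhydride opening and C15 is adjusted to the alcohol level. In 3 the C10–C14 and C1–C2 bonds are cut to a methyl-metal addition across the alkyne of 1 and a formaldehyde quench. The anhydride must open at the non-conjugated carbonyl, and the carbometalation must be syn and regioselective.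

## Other disconnections considered

Alternative 1: The cut is C10–C1 and C5–C4, with C2–C3 joined in a four-membered ring. In the forward direction the enone A2 and the cyclobutene ester A3 would be irradiated to give the cis-anti-cis photoadduct A1, and later thermolysis of the bicyclo[2.2.0]hexane would unveil the C10 vinyl group and the C5 propenoate branch. In its favour: the cis ring fusion fixes the cis relation of the vinyl group and the C5 branch, the quaternary centre forms in one step, and O8, the C6 carbonyl and an oxidised C15 are present from the start. On speed of access to the C5/C10 pair this is better than the chosen plan, which needs the Claisen and metathesis sequence. Against it here: the head-to-head or head-to-tail sense of an enone adding to an electron-poor cyclobutene is hard to predict, and the remote C8 stereocentre must direct the face of addition. A1 is a β-silyloxy ketone, so any C6 enolate used to attach C11 at C7 risks eliminating O8. The cycloreversion needs high temperature with C5 epimerisable, and C7, C6 and the C11–C13 unit would still have to be set one at a time. Mechanistically it is an excited-state step against a ground-state radical step, so it is tin-free but less predictable in regiochemistry. In step count it should be equal up to the ring and longer after it.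

Alternative 2: The cut is C5–C10, made while C2–C3 is joined, so the cyclohexane is traced to the ten-membered diene A5. Heating A5 would give A4 by a Cope rearrangement through a chair transition state. In its favour: it follows the likely biogenesis, it is stereospecific, the (1(10)E,4E) geometry translates directly into the cis vinyl and C5-branch relation, and no reagent is needed. A4 is one fluoride step from the target, so after the key step this plan is clearly shorter than the chosen one, and as a concerted reaction it is cleaner. Against it here: all the difficulty moves into A5. A5 is a medium ring with one trans and one cis trisubstituted alkene, three contiguous stereocentres, both acyl groups and three silicon groups already in place, and it must be closed and then heated without Z to E isomerisation of the side chain. The position of the Cope equilibrium and the choice between chair and boat are not assured for this substitution pattern. Structurally the chosen plan builds the six-membered ring by a reliable closure and adds the oxygens afterwards. Overall step economy is expected to be no better once the synthesis of A5 is counted.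

Alternative 3: The cut is C7–C8. The C7 enolate or enamine of the C6 ketone in the keto aldehyde A7 would add to the C8 aldehyde and close the ring to A6. In its favour: the chemistry is simple and tin-free, and C7 and C8 can equilibrate (C7 by enolisation, C8 by retro-aldol) to the all-equatorial trans arrangement that the target needs. C11–C12 arrives at the carboxyl oxidation level, so no acetal has to be oxidised, and O8 (alcohol) and O6 (ketone) are differentiated without protecting groups. On these two points it is better than the chosen plan. A hydroxyl-directed reduction from O8 would in principle deliver the anti 1,3-diol, which is the required O6 configuration. Against it here: C5–H is the more acidic α-position (it is also allylic), so enolisation toward C7 competes with epimerisation or conjugation at C5. The β-hydroxy ketone can dehydrate or lactonise onto C12. Making A7 requires one terminal alkene of three to be cleaved selectively to the aldehyde. Mechanistically it relies on thermodynamic control where the chosen plan uses the kinetic constraint of a tether. Step count to the ring is similar; the end game would be shorter if the C5 problem could be held.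

Key step: step 13

Assumption: in step 5 the (S,S) antipode of the boron reagent and the iPr2NEt/CH2Cl2 pair are taken to give the (2R,3R) acid through the ketene acetal with the alkenyl group cis to O–B. If either sense proved opposite, the (R,R) antipode or the Et3N/toluene–hexane pair would be substituted without changing the route.

## Route

Step 1
Reactants: 1 pent-1-en-4-yne
Product: 3 (2E)-3-methylhexa-2,5-dien-1-ol, via alkenyldimethylalane 2 (not isolated)
Conditions: Me3Al, Cp2ZrCl2 (cat.), CH2Cl2, 0 °C → rt; then (CH2O)n, THF, 0 °C → rt; aq. work-up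
Reagents that add atoms: trimethylaluminium, C[Al](C)C; formaldehyde (as paraformaldehyde), C=O
Why: Zirconium-catalysed carboalumination adds methyl and aluminium syn across the terminal alkyne, methyl at the internal carbon, to give the E-alkenylalane, which is hydroxymethylated with retention; the isolated alkene does not react.

Step 2
Reactants: 3 (2E)-3-methylhexa-2,5-dien-1-ol; 4 itaconic anhydride
Product: 5 2-methylidene-4-{[(2E)-3-methylhexa-2,5-dien-1-yl]oxy}-4-oxobutanoic acid
Conditions: PhMe, 70 °C, no base
Reagents that add atoms: none
Why: Alcoholysis of the cyclic anhydride should occur at the carbonyl that is not conjugated with the methylene group (more electrophilic, less hindered), giving the half ester with the free acrylic acid; base is avoided to prevent isomerisation to the citraconic series.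

Step 3
Reactants: 5 half ester
Product: 7 (2E)-3-methylhexa-2,5-dien-1-yl 3-(hydroxymethyl)but-3-enoate, via mixed carbonic anhydride 6 (not isolated)
Conditions: i-BuOCOCl, N-methylmorpholine, THF, −15 °C; then NaBH4, THF/H2O, −15 → 0 °C
Reagents that add atoms: none
Why: Mixed-anhydride reduction: borohydride reduces the activated acyl carbon by 1,2-attack and leaves the allyl ester; 7 is a γ-hydroxy ester that could lactonise and is therefore silylated at once.

Step 4
Reactants: 7 hydroxy ester
Product: 8 (2E)-3-methylhexa-2,5-dien-1-yl 3-{[(tert-butyldiphenylsilyl)oxy]methyl}but-3-enoate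
Conditions: TBDPSCl, imidazole, CH2Cl2, 0 °C → rt
Reagents that add atoms: tert-butyl(chloro)diphenylsilane, CC(C)(C)[Si](Cl)(c1ccccc1)c1ccccc1
Why: Silylation of the primary allylic alcohol; the tert-butyldiphenylsilyl group is chosen over the dimethyl analogue because it must survive the aqueous acid of step 14 and the zinc/acetic acid of step 19.

Step 5
Reactants: 8 silyloxy allyl ester
Product: 11 (2R,3R)-2-{3-[(tert-butyldiphenylsilyl)oxy]prop-1-en-2-yl}-3-ethenyl-3-methylhex-5-enoic acid, via boron ketene acetal 9 (not isolated), via boron carboxylate 10 (not isolated)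
Conditions: (S,S)-2-bromo-4,5-diphenyl-1,3-bis{[3,5-bis(trifluoromethyl)phenyl]sulfonyl}-1,3,2-diazaborolidine, iPr2NEt, CH2Cl2, −78 °C; then −20 → 4 °C; aq. work-up
Reagents that add atoms: none
Why: Enantioselective Ireland–Claisen rearrangement through a chiral boron ketene acetal and a chair transition state: the E allyl unit places C9 equatorial and the methyl axial, and the ketene acetal with C4 cis to O–B places C4 equatorial, which gives the C5/C10 relative configuration with vinyl cis to the C5 branch. The C2-symmetric sulfonamide ligand selects the enantiotopic face, and only the α-carbon of the dienolate can reach the allyl terminus.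

Step 6
Reactants: 11 acid
Product: 12 (2R,3R)-2-{3-[(tert-butyldiphenylsilyl)oxy]prop-1-en-2-yl}-3-ethenyl-3-methylhex-5-en-1-ol
Conditions: LiAlH4, Et2O, 0 °C → rt
Reagents that add atoms: none
Why: Hydride reduction of the carboxylic acid to the primary alcohol; the carboxylate is not enolised, so C5 is untouched, and the silyl ether and isolated alkenes are inert.

Step 7
Reactants: 12 primary alcohol
Product: 13 (2R,3R)-2-{3-[(tert-butyldiphenylsilyl)oxy]prop-1-en-2-yl}-3-ethenyl-3-methylhex-5-enal
Conditions: Dess–Martin periodinane, NaHCO3, CH2Cl2, 0 °C → rt; used crude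
Reagents that add atoms: none
Why: Dess–Martin oxidation under buffered, non-basic conditions should give the β,γ-unsaturated aldehyde without epimerisation or conjugation at C5.

Step 8
Reactants: 13 aldehyde
Product: 14 (4R,5R)-4-{3-[(tert-butyldiphenylsilyl)oxy]prop-1-en-2-yl}-5-ethenyl-5-methylocta-1,7-dien-3-ol (both C3 epimers)
Conditions: CH2=CHMgBr, THF, −78 °C
Reagents that add atoms: vinylmagnesium bromide, C=C[Mg]Br
Why: Grignard addition at low temperature outruns enolisation of the hindered aldehyde; the new carbinol centre (C6) is not controlled (the Felkin–Anh preference is expected to favour the unwanted epimer) and is reset in steps 10 and 11.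

Step 9
Reactants: 14 dienol mixture
Product: 15 (5R,6R)-6-{3-[(tert-butyldiphenylsilyl)oxy]prop-1-en-2-yl}-5-ethenyl-5-methylcyclohex-2-en-1-ol (both C1 epimers)
Conditions: first-generation Grubbs catalyst RuCl2(=CHPh)(PCy3)2 (cat.), CH2Cl2, 40 °C
Reagents that add atoms: none
Why: Ring-closing metathesis: the catalyst loads on the unhindered allyl group and closes onto the monosubstituted vinyl carbinol to the six-membered ring; the vinyl group on quaternary C10 and the 1,1-disubstituted C3=C4 are poor partners for this phosphine catalyst.

Step 10
Reactants: 15 cyclohexenol mixture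
Product: 16 (5R,6R)-6-{3-[(tert-butyldiphenylsilyl)oxy]prop-1-en-2-yl}-5-ethenyl-5-methylcyclohex-2-en-1-one
Conditions: MnO2, CH2Cl2, rt
Reagents that add atoms: none
Why: Allylic alcohol oxidation on the MnO2 surface under neutral conditions converges both epimers on one enone without disturbing C5, which is now α to the carbonyl.

Step 11
Reactants: 16 enone
Product: 17 (1R,5R,6R)-6-{3-[(tert-butyldiphenylsilyl)oxy]prop-1-en-2-yl}-5-ethenyl-5-methylcyclohex-2-en-1-ol
Conditions: NaBH4, CeCl3·7H2O, MeOH, −78 °C
Reagents that add atoms: none
Why: Luche 1,2-reduction: the C5 branch and the pseudo-axial C10 vinyl group lie on the same face, so hydride should add to C6 from the opposite face and place O6 cis to both; the weakly acidic medium protects C5 from epimerisation.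

Step 12
Reactants: 17 cyclohexenol; 18 ethyl vinyl ether
Product: 19 O6 2-bromo-1-ethoxyethyl acetal of 17 (either acetal epimer)
Conditions: NBS, CH2Cl2, −40 → 0 °C
Reagents that add atoms: N-bromosuccinimide, O=C1CCC(=O)N1Br
Why: Haloetherification: bromination of the electron-rich enol ether gives an oxocarbenium ion that is captured by O6; the other alkenes are far less nucleophilic, and no stereocentre of the ring is touched.

Step 13
Reactants: 19 bromoacetal; 20 TEMPO (2,2,6,6-tetramethylpiperidin-1-yloxyl)
Product: 21 cis-fused 2-ethoxytetrahydrofuran acetal with the O8 2,2,6,6-tetramethylpiperidin-1-yl ether (acetal carbon as a mixture)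
Conditions: Bu3SnSnBu3, hν (sunlamp, Pyrex), PhH, 80 °C; 20 added by syringe pump
Reagents that add atoms: none
Why: Photolysis of the distannane gives stannyl radicals that abstract bromine from 19; the primary C11 radical adds 5-exo-trig to C7 of the ring alkene, and the secondary C8 radical couples with the nitroxide at a near diffusion-controlled rate, which is a Ueno–Stork haloacetal cyclisation terminated by nitroxide capture. The five-membered acetal ring can only be cis-fused to the cyclohexane, so C11 arrives on the face of O6 and C7 is set by the C6 stereocentre. The nitroxide then approaches C8 from the face opposite the new ring and the axial C10 vinyl group, which sets O8 trans to C11. Coupling of 20 with the uncyclised radical is the competing reaction, so 20 is dosed slowly and its stationary concentration is kept far below that of 19. A hydride-free tin source is used so that the C8 radical cannot be reduced to the simple deoxy product. 5-exo closure onto C7 is preferred over 6-endo attack at C8 and over addition to C3=C4 or the vinyl group, which would need larger or bridged rings. The acetal carbon forms as a mixture that disappears at the lactone stage.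

Step 14
Reactants: 21 ethyl acetal
Product: 22 lactol (C12 hemiacetal, mixture of epimers)
Conditions: 1 M HCl, THF, rt
Reagents that add atoms: water, O
Why: Acid hydrolysis of the cyclic mixed acetal; the alkoxyamine and the tert-butyldiphenylsilyl ether tolerate dilute acid, where the dimethyl analogue would be lost.

Step 15
Reactants: 22 lactol
Product: 23 cis-fused 6,12-lactone with O8 as the tetramethylpiperidinyl ether
Conditions: TEMPO (cat.), PhI(OAc)2, CH2Cl2, rt
Reagents that add atoms: none
Why: Oxoammonium-mediated oxidation of the lactol converges both hemiacetal epimers on one γ-lactone; the alkoxyamine, silyl ether and alkenes are inert to this oxidant.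

Step 16
Reactants: 23 lactone
Product: 26 α-methylene lactone, via Mannich base 24 (not isolated), via methiodide 25 (not isolated)
Conditions: LDA, THF, −78 °C; CH2=NMe2+ I−, −78 °C → rt; then MeI, MeOH, rt; then NaHCO3 (aq), EtOAc
Reagents that add atoms: N,N-dimethylmethylideneammonium iodide (Eschenmoser's salt), C=[N+](C)C.[I-]
Why: α-Methylenation by Mannich reaction of the lactone enolate with the iminium salt on the convex face, N-methylation and E1cB elimination; the C11 stereocentre of 24 is destroyed on elimination, and the hindered piperidine nitrogen is not alkylated.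

Step 17
Reactants: 26 α-methylene lactone
Product: 29 O6-silylated acrylic acid, via lithium carboxylate 27 (not isolated), via bis-silyl compound 28 (not isolated)
Conditions: LiOH, THF/H2O, 0 °C → rt; evaporate, PhMe azeotrope; TBSOTf, 2,6-lutidine, CH2Cl2, −78 → 0 °C; then K2CO3, MeOH/THF/H2O, 0 °C; pH 5 buffer
Reagents that add atoms: lithium hydroxide, [Li+].[OH-]; tert-butyldimethylsilyl trifluoromethanesulfonate, CC(C)(C)[Si](C)(C)OS(=O)(=O)C(F)(F)F
Why: Saponification of the lactone, exhaustive silylation (O6 ether and silyl ester) before the hydroxy acid can reclose, and selective solvolysis of the labile silyl ester; O6 is capped while O8 is still masked as the alkoxyamine, which differentiates the two secondary oxygens.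

Step 18
Reactants: 29 acid
Product: 30 2-(trimethylsilyl)ethyl ester of 29
Conditions: Me3SiCH2CH2OH, EDC·HCl, DMAP (cat.), CH2Cl2, 0 °C → rt
Reagents that add atoms: 2-(trimethylsilyl)ethanol, C[Si](C)(C)CCO
Why: Steglich-type carbodiimide esterification of the acrylic acid; with O6 silylated no lactone can form on activation.

Step 19
Reactants: 30 alkoxyamine ester
Product: 31 O8 alcohol
Conditions: Zn, AcOH/THF/H2O (3:1:1), 50 °C
Reagents that add atoms: none
Why: Reductive cleavage of the N–O bond by zinc in acetic acid; the C8–O bond and its configuration are untouched, and the hindered secondary silyl ether, the diphenylsilyl ether, the silylethyl ester and the acrylate should survive.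

Step 20
Reactants: 32 3-methylfuran-2(5H)-one
Product: 35 4-methoxybenzyl (2Z)-4-(acetyloxy)-2-methylbut-2-enoate, via potassium hydroxy carboxylate 33 (not isolated), via hydroxy ester 34 (not isolated)
Conditions: KOH (1.0 equiv), H2O/THF, 0 °C → rt; lyophilise; 4-MeOC6H4CH2Cl, DMF, 0 °C → rt; then Ac2O, pyridine, DMAP (cat.), 0 °C
Reagents that add atoms: potassium hydroxide, [K+].[OH-]; 4-methoxybenzyl chloride, COc1ccc(CCl)cc1; acetic anhydride, CC(=O)OC(C)=O
Why: Saponification opens the butenolide to the Z hydroxy carboxylate, whose geometry is fixed by the ring; O-alkylation of the carboxylate and immediate acetylation of the primary hydroxyl prevent reclosure.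

Step 21
Reactants: 35 4-methoxybenzyl ester
Product: 36 (2Z)-4-(acetyloxy)-2-methylbut-2-enoic acid
Conditions: CF3CO2H, anisole, CH2Cl2, 0 °C
Reagents that add atoms: none
Why: Acidolysis of the 4-methoxybenzyl ester, with the benzylic cation trapped by anisole; the acetate and the Z-alkene are not affected under these brief conditions.

Step 22
Reactants: 31 O8 alcohol; 36 (2Z)-4-(acetyloxy)-2-methylbut-2-enoic acid
Product: 38 fully protected target, via mixed anhydride 37 (not isolated)
Conditions: 2,4,6-Cl3C6H2COCl, Et3N, PhMe, rt; then 31, DMAP, PhMe, 0 °C → rt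
Reagents that add atoms: none
Why: Yamaguchi esterification: the mixed anhydride transfers the acyl group through the acylpyridinium to O8, the only free hydroxyl; low temperature and a limited amount of the pyridine catalyst are meant to suppress Z to E isomerisation.

Step 23
Reactants: 38 fully protected target
Product: 39 target, 2-[(1S,2S,3R,4R,6S)-6-{[(2Z)-4-(acetyloxy)-2-methylbut-2-enoyl]oxy}-4-ethenyl-2-hydroxy-3-(3-hydroxyprop-1-en-2-yl)-4-methylcyclohexyl]prop-2-enoic acid
Conditions: tris(dimethylamino)sulfonium difluorotrimethylsilicate (TASF), wet DMF, 0 °C → rt; aq. NH4Cl (pH about 5), cold extraction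
Reagents that add atoms: none
Why: Fluoride attacks silicon: the 2-(trimethylsilyl)ethyl ester fragments first to the carboxylate, which cannot lactonise, and the two silyl ethers then fall; this weakly basic fluoride source should spare the acetate and the Z-enoate, and work-up near neutrality avoids closure of the γ-hydroxy acid.

## Compound list

1 | pent-1-en-4-yne | C=CCC#C | starting material
2 | dimethyl[(1E)-2-methylpenta-1,4-dien-1-yl]alumane | C=CC/C(C)=C/[Al](C)C | intermediate
3 | (2E)-3-methylhexa-2,5-dien-1-ol | C=CC/C(C)=C/CO | intermediate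
4 | itaconic anhydride (3-methylideneoxolane-2,5-dione) | C=C1CC(=O)OC1=O | starting material
5 | 2-methylidene-4-{[(2E)-3-methylhexa-2,5-dien-1-yl]oxy}-4-oxobutanoic acid | C=CC/C(C)=C/COC(=O)CC(=C)C(=O)O | intermediate
6 | mixed anhydride of 5 with isobutyl hydrogen carbonate | C=CC/C(C)=C/COC(=O)CC(=C)C(=O)OC(=O)OCC(C)C | intermediate
7 | (2E)-3-methylhexa-2,5-dien-1-yl 3-(hydroxymethyl)but-3-enoate | C=CC/C(C)=C/COC(=O)CC(=C)CO | intermediate
8 | (2E)-3-methylhexa-2,5-dien-1-yl 3-{[(tert-butyldiphenylsilyl)oxy]methyl}but-3-enoate | C=CC/C(C)=C/COC(=O)CC(=C)CO[Si](c1ccccc1)(c1ccccc1)C(C)(C)C | intermediate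
9 | boron ketene acetal of 8 with the (4S,5S)-diazaborolidine, alkenyl group cis to O–B | C=CC/C(C)=C/CO/C(OB1N(S(=O)(=O)c2cc(cc(c2)C(F)(F)F)C(F)(F)F)[C@@H](c2ccccc2)[C@H](c2ccccc2)N1S(=O)(=O)c1cc(cc(c1)C(F)(F)F)C(F)(F)F)=C/C(=C)CO[Si](c1ccccc1)(c1ccccc1)C(C)(C)C | intermediate
10 | B-acyloxy-(4S,5S)-diazaborolidine (boron carboxylate of 11) | C=C[C@@](C)(CC=C)[C@@H](C(=O)OB1N(S(=O)(=O)c2cc(cc(c2)C(F)(F)F)C(F)(F)F)[C@@H](c2ccccc2)[C@H](c2ccccc2)N1S(=O)(=O)c1cc(cc(c1)C(F)(F)F)C(F)(F)F)C(=C)CO[Si](c1ccccc1)(c1ccccc1)C(C)(C)C | intermediate
11 | (2R,3R)-2-{3-[(tert-butyldiphenylsilyl)oxy]prop-1-en-2-yl}-3-ethenyl-3-methylhex-5-enoic acid | C=C[C@@](C)(CC=C)[C@@H](C(=O)O)C(=C)CO[Si](c1ccccc1)(c1ccccc1)C(C)(C)C | intermediate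
12 | (2R,3R)-2-{3-[(tert-butyldiphenylsilyl)oxy]prop-1-en-2-yl}-3-ethenyl-3-methylhex-5-en-1-ol | C=C[C@@](C)(CC=C)[C@@H](CO)C(=C)CO[Si](c1ccccc1)(c1ccccc1)C(C)(C)C | intermediate
13 | (2R,3R)-2-{3-[(tert-butyldiphenylsilyl)oxy]prop-1-en-2-yl}-3-ethenyl-3-methylhex-5-enal | C=C[C@@](C)(CC=C)[C@@H](C=O)C(=C)CO[Si](c1ccccc1)(c1ccccc1)C(C)(C)C | intermediate
14 | (4R,5R)-4-{3-[(tert-butyldiphenylsilyl)oxy]prop-1-en-2-yl}-5-ethenyl-5-methylocta-1,7-dien-3-ol, both C3 epimers | C=C[C@@](C)(CC=C)[C@@H](C(O)C=C)C(=C)CO[Si](c1ccccc1)(c1ccccc1)C(C)(C)C | intermediate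
15 | (5R,6R)-6-{3-[(tert-butyldiphenylsilyl)oxy]prop-1-en-2-yl}-5-ethenyl-5-methylcyclohex-2-en-1-ol, both C1 epimers | C=C[C@@]1(C)CC=CC(O)[C@H]1C(=C)CO[Si](c1ccccc1)(c1ccccc1)C(C)(C)C | intermediate
16 | (5R,6R)-6-{3-[(tert-butyldiphenylsilyl)oxy]prop-1-en-2-yl}-5-ethenyl-5-methylcyclohex-2-en-1-one | C=C[C@@]1(C)CC=CC(=O)[C@H]1C(=C)CO[Si](c1ccccc1)(c1ccccc1)C(C)(C)C | intermediate
17 | (1R,5R,6R)-6-{3-[(tert-butyldiphenylsilyl)oxy]prop-1-en-2-yl}-5-ethenyl-5-methylcyclohex-2-en-1-ol (hydroxyl cis to the C6 branch and the vinyl group) | C=C[C@@]1(C)CC=C[C@@H](O)[C@H]1C(=C)CO[Si](c1ccccc1)(c1ccccc1)C(C)(C)C | intermediate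
18 | ethyl vinyl ether | CCOC=C | starting material
19 | 2-bromo-1-ethoxyethyl ether of 17 at O6 (either acetal epimer; ring centres as in 17) | C=C[C@@]1(C)CC=C[C@@H](OC(OCC)CBr)[C@H]1C(=C)CO[Si](c1ccccc1)(c1ccccc1)C(C)(C)C | intermediate
20 | TEMPO, 2,2,6,6-tetramethylpiperidin-1-yloxyl | CC1(C)CCCC(C)(C)N1[O] | starting material
21 | cis-fused bicyclic acetal: C11–C12(OEt)–O6 ring closed on C6/C7, O8 as 2,2,6,6-tetramethylpiperidin-1-yl ether trans to C11, O15 tert-butyldiphenylsilyl ether; C5, C6, C7, C8, C10 arranged as in 39; C12 as a mixture | C=C[C@@]1(C)C[C@H](ON2C(C)(C)CCCC2(C)C)[C@@H](CC3OCC)[C@@H](O3)[C@H]1C(=C)CO[Si](c1ccccc1)(c1ccccc1)C(C)(C)C | intermediate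
22 | lactol corresponding to 21 (C12 hemiacetal, mixture) | C=C[C@@]1(C)C[C@H](ON2C(C)(C)CCCC2(C)C)[C@@H](CC3O)[C@@H](O3)[C@H]1C(=C)CO[Si](c1ccccc1)(c1ccccc1)C(C)(C)C | intermediate
23 | cis-fused 6,12-lactone (C12 carbonyl, O6 ring oxygen), O8 tetramethylpiperidinyl ether, O15 silyl ether; ring centres as in 39 | C=C[C@@]1(C)C[C@H](ON2C(C)(C)CCCC2(C)C)[C@@H](CC3=O)[C@@H](O3)[C@H]1C(=C)CO[Si](c1ccccc1)(c1ccccc1)C(C)(C)C | intermediate
24 | 11-[(dimethylamino)methyl] derivative of 23 (C11 as formed) | C=C[C@@]1(C)C[C@H](ON2C(C)(C)CCCC2(C)C)[C@@H](C(CN(C)C)C3=O)[C@@H](O3)[C@H]1C(=C)CO[Si](c1ccccc1)(c1ccccc1)C(C)(C)C | intermediate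
25 | trimethylammonium iodide derived from 24 | C=C[C@@]1(C)C[C@H](ON2C(C)(C)CCCC2(C)C)[C@@H](C(C[N+](C)(C)C)C3=O)[C@@H](O3)[C@H]1C(=C)CO[Si](c1ccccc1)(c1ccccc1)C(C)(C)C.[I-] | intermediate
26 | 11(13)-methylene-6,12-lactone, otherwise as 23 | C=C[C@@]1(C)C[C@H](ON2C(C)(C)CCCC2(C)C)[C@@H](C(=C)C3=O)[C@@H](O3)[C@H]1C(=C)CO[Si](c1ccccc1)(c1ccccc1)C(C)(C)C | intermediate
27 | lithium salt of the ring-opened hydroxy acrylic acid from 26 | C=C[C@@]1(C)C[C@H](ON2C(C)(C)CCCC2(C)C)[C@@H](C(=C)C(=O)[O-])[C@@H](O)[C@H]1C(=C)CO[Si](c1ccccc1)(c1ccccc1)C(C)(C)C.[Li+] | intermediate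
28 | O6 tert-butyldimethylsilyl ether, C12 tert-butyldimethylsilyl ester | C=C[C@@]1(C)C[C@H](ON2C(C)(C)CCCC2(C)C)[C@@H](C(=C)C(=O)O[Si](C)(C)C(C)(C)C)[C@@H](O[Si](C)(C)C(C)(C)C)[C@H]1C(=C)CO[Si](c1ccccc1)(c1ccccc1)C(C)(C)C | intermediate
29 | acrylic acid with O6 tert-butyldimethylsilyl ether, O8 tetramethylpiperidinyl ether, O15 tert-butyldiphenylsilyl ether; ring centres as in 39 | C=C[C@@]1(C)C[C@H](ON2C(C)(C)CCCC2(C)C)[C@@H](C(=C)C(=O)O)[C@@H](O[Si](C)(C)C(C)(C)C)[C@H]1C(=C)CO[Si](c1ccccc1)(c1ccccc1)C(C)(C)C | intermediate
30 | 2-(trimethylsilyl)ethyl ester of 29 | C=C[C@@]1(C)C[C@H](ON2C(C)(C)CCCC2(C)C)[C@@H](C(=C)C(=O)OCC[Si](C)(C)C)[C@@H](O[Si](C)(C)C(C)(C)C)[C@H]1C(=C)CO[Si](c1ccccc1)(c1ccccc1)C(C)(C)C | intermediate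
31 | O8 alcohol: 2-(trimethylsilyl)ethyl acrylate with O6 tert-butyldimethylsilyl ether and O15 tert-butyldiphenylsilyl ether; ring centres as in 39 | C=C[C@@]1(C)C[C@H](O)[C@@H](C(=C)C(=O)OCC[Si](C)(C)C)[C@@H](O[Si](C)(C)C(C)(C)C)[C@H]1C(=C)CO[Si](c1ccccc1)(c1ccccc1)C(C)(C)C | intermediate
32 | 3-methylfuran-2(5H)-one | CC1=CCOC1=O | starting material
33 | potassium (2Z)-4-hydroxy-2-methylbut-2-enoate | [K+].[O-]C(=O)/C(C)=C\CO | intermediate
34 | 4-methoxybenzyl (2Z)-4-hydroxy-2-methylbut-2-enoate | COc1ccc(COC(=O)/C(C)=C\CO)cc1 | intermediate
35 | 4-methoxybenzyl (2Z)-4-(acetyloxy)-2-methylbut-2-enoate | COc1ccc(COC(=O)/C(C)=C\COC(C)=O)cc1 | intermediate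
36 | (2Z)-4-(acetyloxy)-2-methylbut-2-enoic acid | OC(=O)/C(C)=C\COC(C)=O | intermediate
37 | mixed anhydride of 36 with 2,4,6-trichlorobenzoic acid | O=C(OC(=O)c1c(Cl)cc(Cl)cc1Cl)/C(C)=C\COC(C)=O | intermediate
38 | 39 as 2-(trimethylsilyl)ethyl ester, O6 tert-butyldimethylsilyl ether and O15 tert-butyldiphenylsilyl ether | C=C[C@@]1(C)C[C@H](OC(=O)/C(C)=C\COC(C)=O)[C@@H](C(=C)C(=O)OCC[Si](C)(C)C)[C@@H](O[Si](C)(C)C(C)(C)C)[C@H]1C(=C)CO[Si](c1ccccc1)(c1ccccc1)C(C)(C)C | intermediate
39 | 2-[(1S,2S,3R,4R,6S)-6-{[(2Z)-4-(acetyloxy)-2-methylbut-2-enoyl]oxy}-4-ethenyl-2-hydroxy-3-(3-hydroxyprop-1-en-2-yl)-4-methylcyclohexyl]prop-2-enoic acid | C=C[C@@]1(C)C[C@H](OC(=O)/C(C)=C\COC(C)=O)[C@@H](C(=C)C(=O)O)[C@@H](O)[C@H]1C(=C)CO | target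

## Step count and least certain steps

Total: 23 steps. Longest linear sequence: 21 steps (steps 1–19, 22 and 23, counted from 1); steps 20 and 21 are a two-step side branch.

Step 13 (key step). The most likely failure is coupling of the nitroxide with the uncyclised C11 radical before ring closure. Both processes are fast and their ratio depends only on the stationary nitroxide concentration. If the nitroxide is starved instead, the C8 radical is lost by disproportionation or atom transfer. The fallback separates cyclisation from oxygen capture. It sets out from 17, which with 18 and N-iodosuccinimide would give the iodoacetal F1. Iodine-atom-transfer cyclisation (Et3B/air, PhH, rt, no nitroxide present) would give the cis-fused C8 iodide F2. Treating F2 with Bu3SnH and an excess of 20 (PhH, 70 °C) would replace iodine by the aminoxy group from the face anti to the ring. A high nitroxide concentration is harmless there because no cyclisation has to compete. The route is rejoined at 21.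

Step 5. The most likely failure is formation of the boron ketene acetal with the wrong geometry, or poor discrimination of the enantiotopic faces for a dienolate that carries a bulky silyloxymethyl group. Either leads to the C5 epimer or to low enantiomeric purity. The fallback gives up reagent control. It sets out from 8, which with LDA and Me3SiCl in THF/DMPU at −78 °C would give the silyl ketene acetal F3 with the alkenyl group cis to O–Si. On warming, F3 rearranges to the racemic trimethylsilyl ester F4, which is hydrolysed on work-up. The racemic acid would be resolved by crystallisation with (S)-1-phenylethylamine, separating the salt F5 of the wanted acid from the salt F6 of its enantiomer. Acidification of F5 returns the route at 11.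

Step 11. The most likely failure is poor facial selectivity of hydride delivery: a small hydride has an intrinsic preference for axial attack and the enone is conformationally mobile, so the O6 epimer may form. The fallback accepts that outcome and inverts it. It sets out from 16, which would be reduced to the trans alcohol F7. Mitsunobu reaction with 4-nitrobenzoic acid (PPh3, DIAD, THF) would give the inverted ester F8. Methanolysis (K2CO3, MeOH) then returns the route at 17.

Step 22. The most likely failures are Z to E isomerisation of the enoate through reversible conjugate addition of the acyl-transfer catalyst, collapse of the activated acid to the butenolide with loss of the acetyl group, and slow acylation of the hindered O8. The fallback builds the alkene on the substrate. It sets out from 31, which would be esterified with 2-(diphenoxyphosphoryl)propanoic acid (EDC, DMAP) to the phosphonate ester F9. A Z-selective Horner–Wadsworth–Emmons olefination of F9 with 2-oxoethyl acetate (NaI, DBU, THF, −78 → 0 °C) returns the route at 38.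

Step 23. The most likely failures are incomplete removal of the hindered O6 silyl ether, loss or migration of the acetate on long exposure to fluoride, and lactonisation during acidification. The fallback stages the deprotection. It sets out from 38, which with HF·pyridine and excess pyridine in THF would lose both silyl ethers while the ester stays, giving the diol ester F10. Brief treatment of F10 with the difluorosilicate then cleaves only the silylethyl ester and returns the route at 39.

## Further compounds

F1 | step 13 | 2-iodo-1-ethoxyethyl ether of 17 at O6 (either acetal epimer) | C=C[C@@]1(C)CC=C[C@@H](OC(OCC)CI)[C@H]1C(=C)CO[Si](c1ccccc1)(c1ccccc1)C(C)(C)C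
F2 | step 13 | cis-fused bicyclic ethyl acetal with iodine at C8 (C8 and acetal carbon as formed) | C=C[C@@]1(C)CC(I)[C@@H](CC3OCC)[C@@H](O3)[C@H]1C(=C)CO[Si](c1ccccc1)(c1ccccc1)C(C)(C)C
F3 | step 5 | trimethylsilyl ketene acetal of 8, alkenyl group cis to O–Si | C=CC/C(C)=C/CO/C(O[Si](C)(C)C)=C/C(=C)CO[Si](c1ccccc1)(c1ccccc1)C(C)(C)C
F4 | step 5 | trimethylsilyl ester of 11, racemic (one enantiomer drawn) | C=C[C@@](C)(CC=C)[C@@H](C(=O)O[Si](C)(C)C)C(=C)CO[Si](c1ccccc1)(c1ccccc1)C(C)(C)C
F5 | step 5 | (S)-1-phenylethylammonium salt of 11 | C=C[C@@](C)(CC=C)[C@@H](C(=O)[O-])C(=C)CO[Si](c1ccccc1)(c1ccccc1)C(C)(C)C.C[C@H]([NH3+])c1ccccc1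
F6 | step 5 | (S)-1-phenylethylammonium salt of the (2S,3S) enantiomer of 11 | C=C[C@](C)(CC=C)[C@H](C(=O)[O-])C(=C)CO[Si](c1ccccc1)(c1ccccc1)C(C)(C)C.C[C@H]([NH3+])c1ccccc1
F7 | step 11 | (1S,5R,6R)-6-{3-[(tert-butyldiphenylsilyl)oxy]prop-1-en-2-yl}-5-ethenyl-5-methylcyclohex-2-en-1-ol (hydroxyl trans to the C6 branch) | C=C[C@@]1(C)CC=C[C@H](O)[C@H]1C(=C)CO[Si](c1ccccc1)(c1ccccc1)C(C)(C)C
F8 | step 11 | 4-nitrobenzoate of 17 | C=C[C@@]1(C)CC=C[C@@H](OC(=O)c2ccc(cc2)[N+](=O)[O-])[C@H]1C(=C)CO[Si](c1ccccc1)(c1ccccc1)C(C)(C)C
F9 | step 22 | O8 2-(diphenoxyphosphoryl)propanoate of 31 | C=C[C@@]1(C)C[C@H](OC(=O)C(C)P(=O)(Oc2ccccc2)Oc2ccccc2)[C@@H](C(=C)C(=O)OCC[Si](C)(C)C)[C@@H](O[Si](C)(C)C(C)(C)C)[C@H]1C(=C)CO[Si](c1ccccc1)(c1ccccc1)C(C)(C)C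
F10 | step 23 | 2-(trimethylsilyl)ethyl ester of 39 with O6 and O15 free | C=C[C@@]1(C)C[C@H](OC(=O)/C(C)=C\COC(C)=O)[C@@H](C(=C)C(=O)OCC[Si](C)(C)C)[C@@H](O)[C@H]1C(=C)CO
A1 | alternative 1 | cis-anti-cis photoadduct, ethyl 9-[(tert-butyldimethylsilyl)oxy]-1-methyl-7-oxotricyclo[4.4.0.0(2,5)]decane-5-carboxylate | O=C1C[C@@H](O[Si](C)(C)C(C)(C)C)C[C@]2(C)[C@H]3CC[C@@]3(C(=O)OCC)[C@H]12
A2 | alternative 1 | (5S)-5-[(tert-butyldimethylsilyl)oxy]-3-methylcyclohex-2-en-1-one | O=C1C[C@@H](O[Si](C)(C)C(C)(C)C)CC(C)=C1
A3 | alternative 1 | ethyl cyclobut-1-ene-1-carboxylate | CCOC(=O)C1=CCC1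
A4 | alternative 2 | 39 as 2-(trimethylsilyl)ethyl ester and 6,15-bis(triethylsilyl) ether | C=C[C@@]1(C)C[C@H](OC(=O)/C(C)=C\COC(C)=O)[C@@H](C(=C)C(=O)OCC[Si](C)(C)C)[C@@H](O[Si](CC)(CC)CC)[C@H]1C(=C)CO[Si](CC)(CC)CC
A5 | alternative 2 | (1(10)E,4E)-cyclodeca-1(10),4-diene with O6 and O15 triethylsilyl ethers, the C7 2-(trimethylsilyl)ethyl acrylate and the O8 (2Z)-4-acetoxy-2-methylbut-2-enoate | C/C1=C\CC/C(CO[Si](CC)(CC)CC)=C\[C@H](O[Si](CC)(CC)CC)[C@H](C(=C)C(=O)OCC[Si](C)(C)C)[C@@H](OC(=O)/C(C)=C\COC(C)=O)C1
A6 | alternative 3 | 3-hydroxycyclohexanone with the C7 ethyl acetate branch (C6 ketone, O8 hydroxyl, O15 tert-butyldimethylsilyl ether) | C=C[C@@]1(C)C[C@H](O)[C@@H](CC(=O)OCC)C(=O)[C@H]1C(=C)CO[Si](C)(C)C(C)(C)C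
A7 | alternative 3 | open-chain keto aldehyde: C8 aldehyde, C6 ketone, C12 ethyl ester, O15 tert-butyldimethylsilyl ether | C=C[C@@](C)(CC=O)[C@@H](C(=O)CCC(=O)OCC)C(=C)CO[Si](C)(C)C(C)(C)C
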